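**Small charge.** A small charge of substrate, 20 mM, meets partner in a closed flask. On the steps thought possible, a substrate molecule opens, joins the second intermediate and becomes target, and target then stands at a fork it can cross both ways, to the isomer of the product and back.

| flask | substrate | partner | temperature | remark | time |
|---|---|---|---|---|---|
| theta | 20 mM | 1 equiv | 50 °C | the very flask that is asked about, followed so far |  |
| delta | 20 mM | 0.67 equiv | 45 °C | run made earlier |  |
| flask | 20 mM | 1.00 equiv | 50 °C |  | 8.0 h |

| theta: time / h | theta: target / % | delta: time / h | delta: target / % |
|---|---|---|---|
| 0.417 | 15 | 0.667 | 10 |
| 0.833 | 26 | 1.33 | 19 |
| 2.00 | 45 | 2.00 | 28 |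
| 5.00 | 38 | 3.00 | 38 |

(standard deviation of a reading: 1.5 percentage points)

- removed target is counted in
- steps thought possible: substrate -> open intermediate; partner -> second intermediate; open intermediate + second intermediate -> target; target <-> isomer of the product
- additions bring no volume worth counting

- north-east: change nothing and wait 15 h more
- north-west: at 8.0 h take out 90% of the target then present, then wait 15 h
- south-west: at 8.0 h add partner, 100% of the amount charged, then wait 15 h
- north: at 8.0 h raise the temperature by 25 K, then wait 15 h

- target, in percent of the substrate first charged, at 8.0 h
- what to do for the largest gain in target; "none" if nothing gains more than 2 percentage points (north-east / north-west / south-west / north / none)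
- target present, with what was taken out counted in, in percent of the substrate first charged, after north-east
- target present, with what was taken out counted in, in percent of the substrate first charged, after north-west

**Slow motion.** In the theta run, the asked flask followed so far, the first instants show target at 15% after 0.417 h, which mostly reads arrival at the fork. By 2.00 h the reading is 45%, with arrival and crossing both at work. At 5.00 h it reads 38%, a fall of 7 percentage points against a scatter of 1.5 points, so crossing has overtaken arrival. The reckoning here takes the last reading as close to rest, an assumption that these readings do not test.

**Resting share.** Dividing that reading by the whole charge gives 38.0% for s, the chance that a molecule which has reached the fork is found as target at rest; it is a reading and carries the scatter. This is thermodynamic control: target is s times what reached the fork. The reckoning here therefore puts target at s, both at 8.0 h and after waiting. Taking out 90% banks that share of target, and the remainder splits again by s, which gives 59.2%, a gain of 21 points. No reading gives s at the higher temperature, so north stays uncounted and the reckoning commits to north-west.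

**The forecast.** It gave 27% now, 12% after north-east and 33% after north-west, and chose north-west, saying: “Heating only speeds the drain.” Its figure for now lies below the reckoning here.

**The flask.** At 8.0 h target stands at 35.6%. North-east gives 34.5%. North-west gives 55.5%, a gain of 20 points. The best option is north, with a gain of 28 points.

    substrate → open intermediate (k = 0.00950 min⁻¹, Ea = 108 kJ mol⁻¹)
    partner → second intermediate (k = 0.143 min⁻¹, Ea = 84.0 kJ mol⁻¹)
    open intermediate + second intermediate → target (k = 7.74 M⁻¹ min⁻¹, Ea = 67.0 kJ mol⁻¹)
    target ⇌ isomer of the product (K = 1.88, k = 0.00779 min⁻¹, Ea = 90.0 kJ mol⁻¹, ΔH = −45.0 kJ mol⁻¹)
    (constants at 50 °C)

**Hot share.** The main reason why target falls short in the flask at 8.0 h is the crossing, both ways: without it target stands at 96.2% against 35.6%. The constants put the resting share at 34.7% at 50 °C. The fork is exothermic toward the isomer, so the rise gives 63.9%, which is 28 points above target now. The way back from isomer to target is part of what pays for north: without it the gain of 28 points becomes −8.1 points.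

**Second flask.** With 0.600 equiv of partner, the limiting reagent, partner falls to 0% and s gives 22.8%; the computed target is 21.2%.

Readings and results were generated by integration for an exercise; scatter was added.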